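**Retrosynthetic overview**

- The target is reached from its C4' silyl ether / methyl ester by desilylation, saponification and acetylation; the benzene ring is the only ring, it is bought intact, and no ring is formed.
- The strategy rests on the 2'E trisubstituted alkene C2'=C3' of the chain ortho to the methoxy group: its C3' methyl is cis to the benzylic C1', and it sits next to the oxygenated C4' stereocentre (R).
- The bonds C3'–CH3 and C1'–C2' are cut together, giving a terminal alkyne that already holds C4' (a C2'≡C3' propargylic silyl ether), trimethylaluminium and a benzylic chloride that carries the cinnamate.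
- The alkyne comes from 4-methylpent-3-enoic acid and trimethylsilylacetylene through a Weinreb amide, a silyl ynone and an asymmetric transfer hydrogenation that sets C4'.
- The benzylic chloride comes from (5-bromo-2-methoxyphenyl)methanol by a Heck reaction with methyl acrylate and then SOCl2.

Key step: step 8

Remark: the chain is numbered C1' (ArCH2) to C7' (the CMe2 carbon); the SMILES is read as 4'R, 2'E and E at the cinnamic double bond, and all starting materials are taken to be commercial.

**Route**

Step 1
Reactants: 1 4-methylpent-3-enoic acid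
Product: 3 N-methoxy-N,4-dimethylpent-3-enamide, via acyl imidazole 2 (not isolated)
Conditions: 1,1'-carbonyldiimidazole (1.1 equiv), CH2Cl2, 0 °C → rt; then MeNH(OMe)·HCl (1.2 equiv), rt
Reagents that add atoms: N,O-dimethylhydroxylamine hydrochloride, CNOC.Cl; 1,1'-carbonyldiimidazole, O=C(n1ccnc1)n1ccnc1 (supplies only the imidazole of 2)
Why: Carbonyldiimidazole activation and aminolysis of the acyl imidazole (amide coupling, Weinreb amide formation) run without strong acid or base, so the β,γ-alkene should stay out of conjugation.

Step 2
Reactants: 3 N-methoxy-N,4-dimethylpent-3-enamide; 4 trimethylsilylacetylene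
Product: 6 6-methyl-1-(trimethylsilyl)hept-5-en-1-yn-3-one, via lithium trimethylsilylacetylide 5 (not isolated)
Conditions: 4 (1.3 equiv), n-BuLi (1.25 equiv), THF, −78 °C; then 3, −78 → 0 °C; inverse quench into cold 1 M HCl
Reagents that add atoms: n-butyllithium, [Li]CCCC (lithium of 5 only)
Why: Weinreb ketone synthesis: the lithium acetylide adds once to give a chelated tetrahedral adduct that collapses to the ynone only on the acidic inverse quench, which also protonates the released N,O-dimethylhydroxylamine so that it cannot add to the ynone.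

Step 3
Reactants: 6 6-methyl-1-(trimethylsilyl)hept-5-en-1-yn-3-one
Product: 7 (R)-6-methyl-1-(trimethylsilyl)hept-5-en-1-yn-3-ol
Conditions: Ru(p-cymene)[(R,R)-TsNCHPhCHPhNH] (1 mol%), i-PrOH, rt
Reagents that add atoms: none
Why: Noyori asymmetric transfer hydrogenation under base-free conditions: the Ru–H/N–H pair passes H2 from 2-propanol to the C=O through a six-membered transition state in which the alkynyl group takes the place an aryl group normally holds, so the (R,R)-catalyst should set the carbinol (future C4') as R while the C≡C and C=C bonds are left alone.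

Step 4
Reactants: 7 (R)-6-methyl-1-(trimethylsilyl)hept-5-en-1-yn-3-ol
Product: 8 (R)-tert-butyldimethyl{[6-methyl-1-(trimethylsilyl)hept-5-en-1-yn-3-yl]oxy}silane
Conditions: TBSCl (1.2 equiv), imidazole (2.5 equiv), DMF, rt
Reagents that add atoms: tert-butyldimethylsilyl chloride, CC(C)(C)[Si](C)(C)Cl
Why: Imidazole-promoted O-silylation of the secondary alcohol is routine, leaves the stereocentre untouched, and is done before C-desilylation so that the volatile free alkynol is never handled.

Step 5
Reactants: 8 (R)-tert-butyldimethyl{[6-methyl-1-(trimethylsilyl)hept-5-en-1-yn-3-yl]oxy}silane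
Product: 9 (R)-3-(tert-butyldimethylsilyloxy)-6-methylhept-5-en-1-yne
Conditions: K2CO3 (0.2 equiv), MeOH, rt
Reagents that add atoms: none
Why: Methanolysis (protodesilylation) of the alkynyl C–SiMe3 bond by catalytic methoxide is selective because an acetylide is a good leaving group from silicon whereas the hindered secondary O–Si(t-Bu)Me2 ether resists K2CO3 in methanol.

Step 6
Reactants: 10 (5-bromo-2-methoxyphenyl)methanol; 11 methyl acrylate
Product: 12 methyl (E)-3-[3-(hydroxymethyl)-4-methoxyphenyl]acrylate
Conditions: 11 (1.5 equiv), Pd(OAc)2 (2 mol%), P(o-tol)3 (6 mol%), Et3N (2 equiv), DMF, 100 °C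
Reagents that add atoms: none
Why: Mizoroki–Heck reaction: zerovalent palladium generated from Pd(OAc)2 inserts into the C–Br bond, syn carbopalladation of the acrylate and syn β-hydride elimination give the E cinnamate, and the free benzylic alcohol is tolerated.

Step 7
Reactants: 12 methyl (E)-3-[3-(hydroxymethyl)-4-methoxyphenyl]acrylate
Product: 13 methyl (E)-3-[3-(chloromethyl)-4-methoxyphenyl]acrylate
Conditions: SOCl2 (1.2 equiv), CH2Cl2, 0 °C → rt
Reagents that add atoms: thionyl chloride, O=S(Cl)Cl
Why: Chlorodehydroxylation through the alkyl chlorosulfite (nucleophilic substitution) is fast at an o-methoxybenzylic carbon, and the enoate, ester and aryl ether do not react with SOCl2.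

Step 8
Reactants: 9 (R)-3-(tert-butyldimethylsilyloxy)-6-methylhept-5-en-1-yne; 14 trimethylaluminium; 13 methyl (E)-3-[3-(chloromethyl)-4-methoxyphenyl]acrylate
Product: 16 methyl (E)-3-{3-[(2E,4R)-4-(tert-butyldimethylsilyloxy)-3,7-dimethylocta-2,6-dien-1-yl]-4-methoxyphenyl}acrylate, via alkenylalane 15 (not isolated)
Conditions: 14 (2.5 equiv), Cp2ZrCl2 (0.3 equiv), ClCH2CH2Cl, 0 °C → rt; solvent and excess Me3Al removed under high vacuum at rt; then THF, 13 (0.85 equiv), Pd(PPh3)4 (5 mol%), rt
Reagents that add atoms: none
Why: Cp2ZrCl2 and Me3Al form a methylzirconocene–chloroaluminate pair that adds Zr–CH3 across the C2'≡C3' triple bond of 9 through a concerted four-centre syn transition state, methyl to the substituted C3' and metal to the unhindered terminal C2', and Zr-to-Al exchange gives the (E)-alkenylalane 15 and returns the catalyst. Zerovalent palladium then inserts into the benzylic C–Cl bond of 13, the sp2 alkenyl group (faster than the sp3 methyls) moves from aluminium to palladium, and reductive elimination forms C1'–C2' with retention of the alkene geometry. The closest known reaction type is the Negishi zirconium-catalysed methylalumination of terminal alkynes followed by palladium-catalysed cross-coupling of the alkenylalane with a benzylic halide. No ring is closed and no stereocentre is created; C4' is a spectator with no acidic or ionisable bond under these conditions and should stay R. The selectivity needed is regio- and syn-selective addition so that the C3' methyl ends cis to C1' (2'E), which the terminal alkyne and the branched, silylated propargylic carbon secure, while the trisubstituted C6'=C7' alkene does not carbometalate. Chemoselectivity toward the cinnamate ester is secured by evaporating the excess Me3Al before 13 is added, so the ester meets only the weakly nucleophilic alkenylalane at room temperature.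

Step 9
Reactants: 16 methyl (E)-3-{3-[(2E,4R)-4-(tert-butyldimethylsilyloxy)-3,7-dimethylocta-2,6-dien-1-yl]-4-methoxyphenyl}acrylate
Product: 17 methyl (E)-3-{3-[(2E,4R)-4-hydroxy-3,7-dimethylocta-2,6-dien-1-yl]-4-methoxyphenyl}acrylate
Conditions: n-Bu4NF (1.5 equiv), THF, 0 °C → rt; aqueous NH4Cl
Reagents that add atoms: none
Why: Fluoride-mediated desilylation, driven by the strong Si–F bond, frees the C4' alcohol without breaking its C–O bond, and the methyl ester and alkenes are inert.

Step 10
Reactants: 17 methyl (E)-3-{3-[(2E,4R)-4-hydroxy-3,7-dimethylocta-2,6-dien-1-yl]-4-methoxyphenyl}acrylate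
Product: 18 (E)-3-{3-[(2E,4R)-4-hydroxy-3,7-dimethylocta-2,6-dien-1-yl]-4-methoxyphenyl}acrylic acid
Conditions: LiOH·H2O (4 equiv), THF/MeOH/H2O 3:1:1, rt; then 1 M HCl to pH 3–4, 0 °C
Reagents that add atoms: lithium hydroxide, [Li+].[OH-]
Why: Ester saponification by acyl–oxygen cleavage is done before acetylation so that two esters never need to be told apart, and the C4' allylic alcohol and the three alkenes are stable to aqueous LiOH at room temperature.

Step 11
Reactants: 18 (E)-3-{3-[(2E,4R)-4-hydroxy-3,7-dimethylocta-2,6-dien-1-yl]-4-methoxyphenyl}acrylic acid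
Product: 20 (E)-3-{3-[(2E,4R)-4-acetoxy-3,7-dimethylocta-2,6-dien-1-yl]-4-methoxyphenyl}acrylic acid, via mixed anhydride 19 (not isolated)
Conditions: Ac2O (3 equiv), pyridine, DMAP (5 mol%), CH2Cl2, 0 °C → rt; then H2O/THF, rt; dilute aqueous HCl wash
Reagents that add atoms: acetic anhydride, CC(=O)OC(C)=O
Why: DMAP-catalysed O-acetylation (nucleophilic acyl transfer) esterifies the C4' alcohol with retention because its C–O bond is not broken, the carboxylic acid is acetylated at the same time to the mixed anhydride 19, and water then attacks the more electrophilic acetyl carbonyl of 19 to return the cinnamic acid while the secondary acetate survives.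

**Compound list**

1 | 4-methylpent-3-enoic acid | CC(C)=CCC(=O)O | starting material
2 | 1-(imidazol-1-yl)-4-methylpent-3-en-1-one (acyl imidazole) | CC(C)=CCC(=O)n1ccnc1 | intermediate
3 | N-methoxy-N,4-dimethylpent-3-enamide | CC(C)=CCC(=O)N(C)OC | intermediate
4 | trimethylsilylacetylene | C#C[Si](C)(C)C | starting material
5 | lithium (trimethylsilyl)acetylide | [Li]C#C[Si](C)(C)C | intermediate
6 | 6-methyl-1-(trimethylsilyl)hept-5-en-1-yn-3-one | CC(C)=CCC(=O)C#C[Si](C)(C)C | intermediate
7 | (R)-6-methyl-1-(trimethylsilyl)hept-5-en-1-yn-3-ol | C[Si](C)(C)C#C[C@@H](CC=C(C)C)O | intermediate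
8 | (R)-tert-butyldimethyl{[6-methyl-1-(trimethylsilyl)hept-5-en-1-yn-3-yl]oxy}silane | C[Si](C)(C)C#C[C@@H](CC=C(C)C)O[Si](C)(C)C(C)(C)C | intermediate
9 | (R)-3-(tert-butyldimethylsilyloxy)-6-methylhept-5-en-1-yne | C#C[C@@H](CC=C(C)C)O[Si](C)(C)C(C)(C)C | intermediate
10 | (5-bromo-2-methoxyphenyl)methanol | COc1ccc(Br)cc1CO | starting material
11 | methyl acrylate | C=CC(=O)OC | starting material
12 | methyl (E)-3-[3-(hydroxymethyl)-4-methoxyphenyl]acrylate | COc1ccc(/C=C/C(=O)OC)cc1CO | intermediate
13 | methyl (E)-3-[3-(chloromethyl)-4-methoxyphenyl]acrylate | COc1ccc(/C=C/C(=O)OC)cc1CCl | intermediate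
14 | trimethylaluminium | C[Al](C)C | starting material
15 | [(1E,3R)-3-(tert-butyldimethylsilyloxy)-2,6-dimethylhepta-1,5-dien-1-yl]dimethylaluminium (alkenylalane) | C[Al](C)/C=C(\C)[C@@H](CC=C(C)C)O[Si](C)(C)C(C)(C)C | intermediate
16 | methyl (E)-3-{3-[(2E,4R)-4-(tert-butyldimethylsilyloxy)-3,7-dimethylocta-2,6-dien-1-yl]-4-methoxyphenyl}acrylate | COc1ccc(/C=C/C(=O)OC)cc1C/C=C(\C)[C@@H](CC=C(C)C)O[Si](C)(C)C(C)(C)C | intermediate
17 | methyl (E)-3-{3-[(2E,4R)-4-hydroxy-3,7-dimethylocta-2,6-dien-1-yl]-4-methoxyphenyl}acrylate | COc1ccc(/C=C/C(=O)OC)cc1C/C=C(\C)[C@@H](CC=C(C)C)O | intermediate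
18 | (E)-3-{3-[(2E,4R)-4-hydroxy-3,7-dimethylocta-2,6-dien-1-yl]-4-methoxyphenyl}acrylic acid | COc1ccc(/C=C/C(=O)O)cc1C/C=C(\C)[C@@H](CC=C(C)C)O | intermediate
19 | acetic (E)-3-{3-[(2E,4R)-4-acetoxy-3,7-dimethylocta-2,6-dien-1-yl]-4-methoxyphenyl}acrylic anhydride (mixed anhydride) | COc1ccc(/C=C/C(=O)OC(C)=O)cc1C/C=C(\C)[C@@H](CC=C(C)C)OC(C)=O | intermediate
20 | (E)-3-{3-[(2E,4R)-4-acetoxy-3,7-dimethylocta-2,6-dien-1-yl]-4-methoxyphenyl}acrylic acid (CNP0206859.1) | COc1ccc(/C=C/C(=O)O)cc1C/C=C(\C)[C@@H](CC=C(C)C)OC(C)=O | target

**Step count**

Total: 11 steps. Longest linear sequence: 9 steps (steps 1–5, 8–11); the aryl branch (steps 6–7) joins at step 8.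

**Steps most likely to fail, and fallbacks**

1. Step 8. Transfer of the alkenyl group from aluminium to benzylpalladium may be slower than attack of the Lewis-acidic aluminium species on the cinnamate or than homocoupling of the benzylic chloride. Incomplete carbometalation of the hindered propargylic ether would also carry unreacted alkyne into the coupling. The fallback separates the two stages and reverses the polarity of the coupling. It sets out from 15, made as in step 8. Iodinolysis (I2, THF, −30 → 0 °C) should give the vinyl iodide (R,E)-tert-butyl[(1-iodo-2,6-dimethylhepta-1,5-dien-3-yl)oxy]dimethylsilane F1, which can be purified. Separately, zinc insertion into 13 (Zn dust, LiCl, THF, rt) should give the ester-tolerant benzylic zinc reagent {[2-methoxy-5-((E)-3-methoxy-3-oxoprop-1-en-1-yl)phenyl]methyl}zinc chloride F2. Negishi coupling of F1 with F2 (Pd(PPh3)4 5 mol%, THF, rt) forms the same C1'–C2' bond and comes back to the route at 16.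

2. Step 3. The C5=C6 double bond of the skipped enynone may migrate into conjugation during the slow hydrogen transfer, or reversible transfer may erode the enantiomeric purity. The fallback sets the configuration by resolution and sets out from 6. Luche reduction (NaBH4, CeCl3·7H2O, MeOH, −40 °C) should give racemic 6-methyl-1-(trimethylsilyl)hept-5-en-1-yn-3-ol F3 within minutes, before the alkene can move. K2CO3 in MeOH then gives racemic 6-methylhept-5-en-1-yn-3-ol F4. F4 is resolved by lipase-catalysed acetylation (immobilised Candida antarctica lipase B, vinyl acetate, hexane, rt). By the empirical size rule for lipases (ethynyl as the medium group, prenylmethyl as the large one) the S alcohol should be acetylated, so running past half conversion should leave (R)-6-methylhept-5-en-1-yn-3-ol F5 in high enantiomeric purity. Silylation of F5 (TBSCl, imidazole, DMF) comes back to the route at 9.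

3. Step 2. The basic acetylide may enolise the doubly activated C2 methylene of the amide instead of adding, or the ynone may isomerise or take up the released amine during the quench. The fallback forms the same acyl–alkynyl bond without a basic carbanion or an amine and sets out from 1. 1-Chloro-N,N,2-trimethylprop-1-en-1-amine (CH2Cl2, 0 °C) should give 4-methylpent-3-enoyl chloride F6 under neutral conditions free of HCl. Acylative Stille coupling of F6 with tributyl[(trimethylsilyl)ethynyl]stannane (PdCl2(PPh3)2 2 mol%, toluene, 60 °C) comes back to the route at 6.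

**Further compounds**

F1 | step 8 | (R,E)-tert-butyl[(1-iodo-2,6-dimethylhepta-1,5-dien-3-yl)oxy]dimethylsilane | I/C=C(\C)[C@@H](CC=C(C)C)O[Si](C)(C)C(C)(C)C
F2 | step 8 | {[2-methoxy-5-((E)-3-methoxy-3-oxoprop-1-en-1-yl)phenyl]methyl}zinc chloride | COc1ccc(/C=C/C(=O)OC)cc1C[Zn]Cl
F3 | step 3 | racemic 6-methyl-1-(trimethylsilyl)hept-5-en-1-yn-3-ol | C[Si](C)(C)C#CC(O)CC=C(C)C
F4 | step 3 | racemic 6-methylhept-5-en-1-yn-3-ol | C#CC(O)CC=C(C)C
F5 | step 3 | (R)-6-methylhept-5-en-1-yn-3-ol | C#C[C@@H](CC=C(C)C)O
F6 | step 2 | 4-methylpent-3-enoyl chloride | CC(C)=CCC(=O)Cl
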